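Numbering: ring A is the fused guaiacol ring. Ring B is the dihydro ring (C1 vinylic CH, C2 acyl-bearing carbon, C3 stereocentre, C4 benzylic CH2). Ring D is the 4-hydroxy-3-methoxybenzoyl arene.
Retrosynthesis: take off two phenol benzyl groups. Cut the ketone carbon–ring D bond and close the acyl carbon onto the C3–CH2OH oxygen to give a temporary γ-lactone, ring C. Add water back across C1=C2, then cut C1–C2 and C3–C4 together.
Enabling feature: C1 and C4 are ortho substituents of ring A at the aldehyde and methyl oxidation levels. That is an o-tolualdehyde, whose photoenol is a hydroxy-o-quinodimethane (diene C1=C8a–C4a=C4). C2–C3, with its carbonyl on C2 and its CH2O on C3, is exactly furan-2(5H)-one.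
Forward: ring A is bought as creosol and formylated. Ring B is closed onto the preformed ring C in one photoenolization/Diels–Alder event, and dehydration installs C1=C2. The ring D aryllithium opens ring C to the ketone and the free CH2OH, and debenzylation ends the route.
Stereochemistry: C3 (R) is set in the cycloaddition by a titanium TADDOLate that selects one face of the butenolide. The two helper stereocentres (C1, C2) vanish on dehydration, and no later step touches C3–H.
Key step: step 3

Assumption: the titanium complex of (R,R)-TADDOL, (4R,5R)-2,2-dimethyl-α,α,α′,α′-tetraphenyl-1,3-dioxolane-4,5-dimethanol, is taken to leave open the face of furan-2(5H)-one that is Re at its C4, which leads to (3aR). Should a trial run show the opposite sense, the equally available (S,S)-ligand is used and nothing else changes.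

Step 1
Reactants: 1 2-methoxy-4-methylphenol (creosol)
Product: 2 1-(benzyloxy)-2-methoxy-4-methylbenzene
Conditions: BnBr, K2CO3, DMF, rt
Reagents that add atoms: benzyl bromide, BrCc1ccccc1
Why: Williamson ether synthesis of a phenoxide with a primary benzylic bromide; the benzyl ether withstands POCl3, Ti(OiPr)4, 365 nm light and aryllithium and leaves the OMe group as the strongest director for step 2.

Step 2
Reactants: 2 1-(benzyloxy)-2-methoxy-4-methylbenzene
Product: 4 5-(benzyloxy)-4-methoxy-2-methylbenzaldehyde, via aryl iminium chloride 3 (not isolated)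
Conditions: POCl3, DMF, 0 to 90 °C; then ice-water
Reagents that add atoms: N,N-dimethylformamide, CN(C)C=O; water, O
Why: Vilsmeier–Haack formylation, which on 3,4-dialkoxytoluenes attacks the carbon para to an alkoxy group and ortho to CH3; here that is the carbon para to OMe (the position para to OBn is blocked by CH3), and water then hydrolyses iminium 3 to the aldehyde.

Step 3
Reactants: 4 5-(benzyloxy)-4-methoxy-2-methylbenzaldehyde; 5 furan-2(5H)-one
Product: 7 (3aR,9R,9aR)-7-(benzyloxy)-9-hydroxy-6-methoxy-3a,4,9,9a-tetrahydronaphtho[2,3-c]furan-1(3H)-one (all-cis), via (E)-photoenol 6 (not isolated)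
Conditions: Ti(OiPr)4 (2 equiv), (R,R)-TADDOL (2 equiv), 5 (3 equiv), degassed toluene, hν (365 nm), rt, Ar; then aq. NaHCO3
Reagents that add atoms: none
Why: Absorption of 365 nm light by 4 gives the carbonyl triplet, which abstracts a hydrogen atom from the ortho CH3 (1,5-transfer) and relaxes to the long-lived (E)-hydroxy-o-quinodimethane 6; its OH exchanges for an isopropoxide on the titanium TADDOLate, the lactone carbonyl of 5 binds the same Lewis-acidic metal, and the templated pair undergoes a concerted suprafacial [4+2] cycloaddition driven by the return of aromaticity to ring A. The closest known reaction type is the Ti(OiPr)4/TADDOL-mediated enantioselective photoenolization/Diels–Alder reaction of electron-rich 2-methylbenzaldehydes with butenolides and cyclic enones. Ring B is the only ring closed, by an intermolecular [4+2] cycloaddition that makes C9–C9a and C4–C3a (C1–C2 and C4–C3 of the target) at once, while ring C is carried in intact and ends up cis-fused because its ring alkene can only add suprafacially. C3a and C9a are fixed together by the face of 5 that the chiral diolate leaves open, and C9 follows from the E geometry of 6 and the titanium-bridged endo transition state, which puts the C9 oxygen cis to the lactone carbonyl. The step needs regioselectivity and facial selectivity: the donor oxygen of 6 makes its CH2 terminus the nucleophilic end, which pairs with the electrophilic β-carbon of 5, and the O–Ti–O=C bridge can only span the neighbouring atoms C9 and C9a, so both effects give the required orientation. Endo/exo selectivity is not critical because C9 and C9a are flattened in step 4 and only C3a survives, and 5 is transparent at 365 nm and cannot undergo the E/Z isomerization that an open-chain aryl enone could.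

Step 4
Reactants: 7 (3aR,9R,9aR)-7-(benzyloxy)-9-hydroxy-6-methoxy-3a,4,9,9a-tetrahydronaphtho[2,3-c]furan-1(3H)-one
Product: 9 (3aR)-7-(benzyloxy)-6-methoxy-3a,4-dihydronaphtho[2,3-c]furan-1(3H)-one, via C9 mesylate 8 (not isolated)
Conditions: MsCl, Et3N (excess), CH2Cl2, 0 °C to rt
Reagents that add atoms: none
Why: Mesylation and in situ E1cB/E2 elimination of a β-sulfonyloxy lactone: C9a–H is α to the lactone carbonyl and anti to the benzylic C9 leaving group, the new alkene is conjugated to ring A and to the carbonyl, and C3a–H stays untouched because it sits on the α-carbon of the new enoate (cross-conjugated, not vinylogously acidic).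

Step 5
Reactants: 10 4-bromo-2-methoxyphenol
Product: 11 1-(benzyloxy)-4-bromo-2-methoxybenzene
Conditions: BnBr, K2CO3, DMF, rt
Reagents that add atoms: benzyl bromide, BrCc1ccccc1
Why: Williamson ether synthesis as in step 1; it removes the acidic phenol proton so that bromine–lithium exchange is possible in step 6.

Step 6
Reactants: 11 1-(benzyloxy)-4-bromo-2-methoxybenzene; 9 (3aR)-7-(benzyloxy)-6-methoxy-3a,4-dihydronaphtho[2,3-c]furan-1(3H)-one
Product: 14 [(3R)-7-(benzyloxy)-3-(hydroxymethyl)-6-methoxy-3,4-dihydronaphthalen-2-yl][4-(benzyloxy)-3-methoxyphenyl]methanone, via aryllithium 12 (not isolated), via lithium lactolate 13 (not isolated)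
Conditions: 11, n-BuLi, THF, −78 °C; cannulated into 9, THF, −78 °C; AcOH, −78 °C to rt
Reagents that add atoms: none
Why: Bromine–lithium exchange followed by 1,2-addition of the hard aryllithium to the lactone carbonyl (monoaddition of an organolithium to a γ-lactone): lactolate 13 persists at −78 °C, so the ketone appears only after the acidic quench when no nucleophile is left, ring C opens to the conjugated aryl ketone and the free CH2OH, and C3 is not involved.

Step 7
Reactants: 14 [(3R)-7-(benzyloxy)-3-(hydroxymethyl)-6-methoxy-3,4-dihydronaphthalen-2-yl][4-(benzyloxy)-3-methoxyphenyl]methanone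
Product: 15 [(3R)-7-hydroxy-3-(hydroxymethyl)-6-methoxy-3,4-dihydronaphthalen-2-yl](4-hydroxy-3-methoxyphenyl)methanone (target)
Conditions: BCl3, C6HMe5, CH2Cl2, −78 °C; then CHCl3/MeOH, aqueous work-up
Reagents that add atoms: none
Why: Lewis acid debenzylation of aryl benzyl ethers with a cation scavenger: BCl3 ionizes the O–CH2Ph bonds at −78 °C and pentamethylbenzene traps the benzyl cations by Friedel–Crafts alkylation, which spares the C1=C2 alkene that hydrogenolysis would saturate, the two aryl methyl ethers and the C3 stereocentre.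

Compound list
1 | 2-methoxy-4-methylphenol (creosol) | Cc1ccc(O)c(OC)c1 | starting material
2 | 1-(benzyloxy)-2-methoxy-4-methylbenzene | Cc1ccc(OCc2ccccc2)c(OC)c1 | intermediate
3 | N-[5-(benzyloxy)-4-methoxy-2-methylbenzylidene]-N-methylmethanaminium chloride | C[N+](C)=Cc1cc(OCc2ccccc2)c(OC)cc1C.[Cl-] | intermediate
4 | 5-(benzyloxy)-4-methoxy-2-methylbenzaldehyde | Cc1cc(OC)c(OCc2ccccc2)cc1C=O | intermediate
5 | furan-2(5H)-one | O=C1C=CCO1 | starting material
6 | (E)-[3-(benzyloxy)-4-methoxy-6-methylidenecyclohexa-2,4-dien-1-ylidene]methanol (photoenol, held on titanium through its oxygen) | O/C=C1\C=C(OCc2ccccc2)C(OC)=CC1=C | intermediate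
7 | (3aR,9R,9aR)-7-(benzyloxy)-9-hydroxy-6-methoxy-3a,4,9,9a-tetrahydronaphtho[2,3-c]furan-1(3H)-one | O[C@H]1c2cc(OCc3ccccc3)c(OC)cc2C[C@H]2COC(=O)[C@@H]12 | intermediate
8 | (3aR,9R,9aR)-7-(benzyloxy)-6-methoxy-1-oxo-1,3,3a,4,9,9a-hexahydronaphtho[2,3-c]furan-9-yl methanesulfonate | CS(=O)(=O)O[C@H]1c2cc(OCc3ccccc3)c(OC)cc2C[C@H]2COC(=O)[C@@H]12 | intermediate
9 | (3aR)-7-(benzyloxy)-6-methoxy-3a,4-dihydronaphtho[2,3-c]furan-1(3H)-one | O=C1OC[C@@H]2Cc3cc(OC)c(OCc4ccccc4)cc3C=C12 | intermediate
10 | 4-bromo-2-methoxyphenol | Oc1ccc(Br)cc1OC | starting material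
11 | 1-(benzyloxy)-4-bromo-2-methoxybenzene | COc1cc(Br)ccc1OCc1ccccc1 | intermediate
12 | [4-(benzyloxy)-3-methoxyphenyl]lithium | [Li]c1ccc(OCc2ccccc2)c(OC)c1 | intermediate
13 | lithium (3aR)-7-(benzyloxy)-1-[4-(benzyloxy)-3-methoxyphenyl]-6-methoxy-1,3,3a,4-tetrahydronaphtho[2,3-c]furan-1-olate (C1 configuration not defined) | [Li]OC1(c4ccc(OCc5ccccc5)c(OC)c4)OC[C@@H]2Cc3cc(OC)c(OCc4ccccc4)cc3C=C12 | intermediate
14 | [(3R)-7-(benzyloxy)-3-(hydroxymethyl)-6-methoxy-3,4-dihydronaphthalen-2-yl][4-(benzyloxy)-3-methoxyphenyl]methanone | COc1cc(C(=O)C2=Cc3cc(OCc4ccccc4)c(OC)cc3C[C@H]2CO)ccc1OCc1ccccc1 | intermediate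
15 | [(3R)-7-hydroxy-3-(hydroxymethyl)-6-methoxy-3,4-dihydronaphthalen-2-yl](4-hydroxy-3-methoxyphenyl)methanone | COc1cc(C(=O)C2=Cc3cc(O)c(OC)cc3C[C@H]2CO)ccc1O | target

Total step count: 7. Longest linear sequence: 6 (steps 1, 2, 3, 4, 6, 7).

Steps most likely to fail

Step 3. The risk is poor discrimination between the two faces of the small, flat butenolide by the chiral titanium complex, which would lower the enantiomeric purity at C3a. The fallback takes the stereochemistry from a classical resolution instead of a chiral Lewis acid. It sets out from 4 and 5 and comes back at 9. The cycloaddition is run with Ti(OiPr)4 alone and should give the racemic all-cis hydroxy lactone F1. Steglich esterification of the C9 hydroxyl with (S)-O-methylmandelic acid (DCC, DMAP, CH2Cl2, 0 °C) gives the (3aR,9R,9aR) mandelate F2 and the (3aS,9S,9aS) mandelate F3. These are diastereomers and are separated by crystallization or chromatography. DBU in CH2Cl2 then expels the mandelate from F2 along the elimination pathway of step 4 and delivers 9, so the resolving group doubles as the leaving group.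

Step 6. The risks are premature collapse of the lactolate followed by a second addition of the aryllithium, and competing conjugate addition at C9. The fallback transfers the acyl group through a Weinreb amide instead of opening the lactone directly. It sets out from 9 and comes back at 14.
- MeNH(OMe)·HCl and AlMe3 in CH2Cl2 (0 °C to rt) open ring C to the hydroxy Weinreb amide F4.
- F4 is silylated at once (TBSCl, imidazole, DMF) to stop relactonization, giving the silyl ether Weinreb amide F5.
- Aryllithium 12 (from 11, as in step 6) adds once to F5 at −78 °C through the stable chelated adduct and gives the silyl-protected ketone F6.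
- Bu4NF buffered with AcOH (THF, 0 °C) frees the primary alcohol and gives 14.

Step 7. The risks are loss of an aryl methyl group next to a freshly liberated phenol and acid-induced damage or aromatization of ring B. The fallback moves the debenzylation to a stage without an alkene and finishes with fluoride-labile groups. It sets out from 7 and 10 and comes back at 15.
- Hydrogenolysis of 7 (H2, Pd/C, EtOAc, rt) should give the phenol hydroxy lactone F7.
- TBSCl (1 equiv), imidazole, DMF, 0 °C silylates the more acidic phenol to the aryl silyl ether hydroxy lactone F8.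
- MsCl/Et3N as in step 4 gives the silyl-protected unsaturated lactone F9.
- Separately, 10 is silylated (TBSCl, imidazole, DMF) to the silyl-protected aryl bromide F10, which with n-BuLi (THF, −78 °C) gives the silyl-protected aryllithium F11.
- Addition of F11 to F9 and an AcOH quench as in step 6 gives the bis(silyl ether) ketone F12.
- Bu4NF buffered with AcOH (THF, 0 °C) removes both silyl groups under nearly neutral conditions and gives 15.

Further compounds
F1 | step 3 | racemic all-cis 7-(benzyloxy)-9-hydroxy-6-methoxy-3a,4,9,9a-tetrahydronaphtho[2,3-c]furan-1(3H)-one (both enantiomers written) | O[C@H]1c2cc(OCc3ccccc3)c(OC)cc2C[C@H]2COC(=O)[C@@H]12.O[C@@H]1c2cc(OCc3ccccc3)c(OC)cc2C[C@@H]2COC(=O)[C@H]12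
F2 | step 3 | (3aR,9R,9aR)-7-(benzyloxy)-6-methoxy-1-oxo-1,3,3a,4,9,9a-hexahydronaphtho[2,3-c]furan-9-yl (S)-2-methoxy-2-phenylacetate | CO[C@H](C(=O)O[C@H]1c2cc(OCc3ccccc3)c(OC)cc2C[C@H]2COC(=O)[C@@H]12)c1ccccc1
F3 | step 3 | (3aS,9S,9aS)-7-(benzyloxy)-6-methoxy-1-oxo-1,3,3a,4,9,9a-hexahydronaphtho[2,3-c]furan-9-yl (S)-2-methoxy-2-phenylacetate | CO[C@H](C(=O)O[C@@H]1c2cc(OCc3ccccc3)c(OC)cc2C[C@@H]2COC(=O)[C@H]12)c1ccccc1
F4 | step 6 | (3R)-7-(benzyloxy)-3-(hydroxymethyl)-N,6-dimethoxy-N-methyl-3,4-dihydronaphthalene-2-carboxamide | CON(C)C(=O)C1=Cc2cc(OCc3ccccc3)c(OC)cc2C[C@H]1CO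
F5 | step 6 | (3R)-7-(benzyloxy)-3-{[(tert-butyldimethylsilyl)oxy]methyl}-N,6-dimethoxy-N-methyl-3,4-dihydronaphthalene-2-carboxamide | CON(C)C(=O)C1=Cc2cc(OCc3ccccc3)c(OC)cc2C[C@H]1CO[Si](C)(C)C(C)(C)C
F6 | step 6 | [(3R)-7-(benzyloxy)-3-{[(tert-butyldimethylsilyl)oxy]methyl}-6-methoxy-3,4-dihydronaphthalen-2-yl][4-(benzyloxy)-3-methoxyphenyl]methanone | COc1cc(C(=O)C2=Cc3cc(OCc4ccccc4)c(OC)cc3C[C@H]2CO[Si](C)(C)C(C)(C)C)ccc1OCc1ccccc1
F7 | step 7 | (3aR,9R,9aR)-7,9-dihydroxy-6-methoxy-3a,4,9,9a-tetrahydronaphtho[2,3-c]furan-1(3H)-one | O[C@H]1c2cc(O)c(OC)cc2C[C@H]2COC(=O)[C@@H]12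
F8 | step 7 | (3aR,9R,9aR)-7-[(tert-butyldimethylsilyl)oxy]-9-hydroxy-6-methoxy-3a,4,9,9a-tetrahydronaphtho[2,3-c]furan-1(3H)-one | O[C@H]1c2cc(O[Si](C)(C)C(C)(C)C)c(OC)cc2C[C@H]2COC(=O)[C@@H]12
F9 | step 7 | (3aR)-7-[(tert-butyldimethylsilyl)oxy]-6-methoxy-3a,4-dihydronaphtho[2,3-c]furan-1(3H)-one | O=C1OC[C@@H]2Cc3cc(OC)c(O[Si](C)(C)C(C)(C)C)cc3C=C12
F10 | step 7 | (4-bromo-2-methoxyphenoxy)(tert-butyl)dimethylsilane | COc1cc(Br)ccc1O[Si](C)(C)C(C)(C)C
F11 | step 7 | {4-[(tert-butyldimethylsilyl)oxy]-3-methoxyphenyl}lithium | [Li]c1ccc(O[Si](C)(C)C(C)(C)C)c(OC)c1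
F12 | step 7 | {(3R)-7-[(tert-butyldimethylsilyl)oxy]-3-(hydroxymethyl)-6-methoxy-3,4-dihydronaphthalen-2-yl}{4-[(tert-butyldimethylsilyl)oxy]-3-methoxyphenyl}methanone | COc1cc(C(=O)C2=Cc3cc(O[Si](C)(C)C(C)(C)C)c(OC)cc3C[C@H]2CO)ccc1O[Si](C)(C)C(C)(C)C
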